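The route rests on cutting two bonds of the five-membered ring, C1–C2 and C4–C5 (guaiane numbering). This turns C2–C3–C4–C15 into a but-3-ynyl radical and leaves the seven-membered ring as a fully substituted cyclohept-2-enone. The feature exploited is that the fusion bond C1–C5 is the β,α-bond of a C6 carbonyl, and that the C4 methyl carbinol is a hydrated exocyclic alkene. One radical [3+2] annulation (addition at C1, 5-exo-dig closure from C5) makes both bonds, the last ring and the cis C1/C5 fusion. Its precursor is monocyclic enone 9, which already carries the C10 silyl ether and the masked C11–C13 triol on C7.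

Key step: step 6

Numbering and faces: guaiane numbering is used throughout (five-membered ring C1–C5; seven-membered ring C1, C5–C10; C14 on C10; C15 on C4; C11–C13 on C7). α is the face of H1, H5 and H7 in the target, β the opposite face.
Assumption: the quinidine-derived primary amine salt is taken to deliver the (1R,7R)-epoxide 2. If its sense of induction is the opposite, the quinine-derived pseudoenantiomer is used and nothing else changes.

Step 1
Reactants: 1 3-methylcyclohept-2-en-1-one
Product: 2 (1R,7R)-7-methyl-8-oxabicyclo[5.1.0]octan-2-one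
Conditions: 9-amino-9-deoxy-epi-quinidine (10 mol %), CF3CO2H (20 mol %), 50% aq H2O2 (1.5 equiv), dioxane, 50 °C
Reagents that add atoms: hydrogen peroxide, OO
Why: This is an iminium-catalysed Weitz–Scheffer-type epoxidation of a cyclic enone, in which the chiral primary amine salt should select the enone face and so set C10 (and transiently C1) with oxygen on the α face.

Step 2
Reactants: 2 (1R,7R)-7-methyl-8-oxabicyclo[5.1.0]octan-2-one
Product: 4 (R)-1-methylcyclohept-2-en-1-ol, via epoxy hydrazone 3 (not isolated)
Conditions: N2H4·H2O (3 equiv), AcOH (cat.), MeOH, 0 °C to rt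
Reagents that add atoms: none
Why: In this Wharton transposition the hydrazone opens the epoxide and loses N2, which should give the C1=C5 alkene, and the C10–O bond is never broken, so C10 keeps its configuration.

Step 3
Reactants: 4 (R)-1-methylcyclohept-2-en-1-ol
Product: 5 (R)-triethyl[(1-methylcyclohept-2-en-1-yl)oxy]silane
Conditions: Et3SiOTf (1.3 equiv), 2,6-lutidine (2 equiv), CH2Cl2, −78 to 0 °C
Reagents that add atoms: triethylsilyl trifluoromethanesulfonate, CC[Si](CC)(CC)OS(=O)(=O)C(F)(F)F
Why: A hindered tertiary alcohol needs the silyl triflate, and the resulting ether blocks oxidative allylic transposition in step 4 and later serves as the stereocontrol element on the α face.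

Step 4
Reactants: 5 (R)-triethyl[(1-methylcyclohept-2-en-1-yl)oxy]silane
Product: 6 (R)-4-methyl-4-(triethylsilyloxy)cyclohept-2-en-1-one
Conditions: Rh2(cap)4 (dirhodium tetrakis(caprolactamate), 1 mol %), t-BuOOH (5 equiv), K2CO3 (0.5 equiv), CH2Cl2, rt
Reagents that add atoms: tert-butyl hydroperoxide, CC(C)(C)OO
Why: In this radical allylic C–H oxidation (Kharasch type) C6 is the only allylic CH2, because C10 is quaternary, so the enone C6(=O)–C5=C1 should form regioselectively without touching C10.

Step 5
Reactants: 6 (R)-4-methyl-4-(triethylsilyloxy)cyclohept-2-en-1-one; 7 2,2-dimethyl-1,3-dioxan-5-one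
Product: 9 (4R,7S)-7-(5-hydroxy-2,2-dimethyl-1,3-dioxan-5-yl)-4-methyl-4-(triethylsilyloxy)cyclohept-2-en-1-one, via lithium dienolate 8 (not isolated)
Conditions: LDA (1.1 equiv), THF, −78 °C; 7 (1.3 equiv), −78 °C, short contact; AcOH quench at −78 °C
Reagents that add atoms: none
Why: In this lithium enolate aldol addition only C7 can be deprotonated (C10 is quaternary), and ketone 7 should reach the flat cross-conjugated dienolate on the β face, anti to the pseudo-axial C10 silyloxy group and staggered to the pseudo-axial C8–H, which sets C7 with the side chain β.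

Step 6
Reactants: 9 (4R,7S)-7-(5-hydroxy-2,2-dimethyl-1,3-dioxan-5-yl)-4-methyl-4-(triethylsilyloxy)cyclohept-2-en-1-one; 10 4-iodobut-1-yne
Product: 14 11-hydroxy-12,13-isopropylidenedioxy-10α-triethylsilyloxy-1αH,5αH,7αH-guai-4(15)-en-6-one, via but-3-ynyl radical 11 (not isolated), via C5 radical 12 (not isolated), via vinyl radical 13 (not isolated)
Conditions: 10 (4 equiv), 9 (0.02 M), toluene, 80 °C; (Me3Si)3SiH (3 equiv) and AIBN (0.2 equiv) added by syringe pump over 6 h
Reagents that add atoms: none
Why: The silyl radical abstracts iodine from 10, the nucleophilic primary radical 11 adds to C1 (the β-carbon of the enone, Giese addition), the C5 radical 12 closes on the pendant alkyne, and the vinyl radical 13 takes hydrogen from the silane, which carries the chain. The closest known reaction type is the radical [3+2] annulation of homopropargyl halides with electron-poor alkenes (tandem Giese addition and hex-5-ynyl cyclization). The only ring closed is the cyclopentane C1–C5, in the 5-exo-dig mode. C1 is controlled by C10, whose C–O bond should stand pseudo-axial and antiperiplanar to the incoming radical (Felkin–Anh-type), so that C2 enters on the β face trans to OSiEt3; C5 is controlled by the three-atom tether, which reaches C5 only on the face it occupies at C1 and so gives the cis fusion with H1 and H5 both α. The step needs iodine abstraction to outrun hydrosilylation of the alkyne (secured by the weak C–I bond and the excess of 10) and ring closure of 12 to outrun its reduction (secured by slow silane addition at high dilution). C7, C10, the ketal and the free C11 hydroxyl should be untouched under these neutral conditions.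

Step 7
Reactants: 14 11-hydroxy-12,13-isopropylidenedioxy-10α-triethylsilyloxy-1αH,5αH,7αH-guai-4(15)-en-6-one
Product: 15 12,13-isopropylidenedioxy-10α-triethylsilyloxy-1αH,5αH,7αH-guai-4(15)-ene-6α,11-diol
Conditions: Me4NBH(OAc)3 (6 equiv), MeCN/AcOH (1:1), −30 to −10 °C
Reagents that add atoms: none
Why: In this Evans–Saksena reduction the only free hydroxyl (C11–OH, on the β side chain) binds boron and should deliver hydride to C6 from the β face through a six-membered transition state, which gives the 6α-alcohol trans to C11, while the reagent alone does not reduce the ketone.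

Step 8
Reactants: 15 12,13-isopropylidenedioxy-10α-triethylsilyloxy-1αH,5αH,7αH-guai-4(15)-ene-6α,11-diol
Product: 17 12,13-isopropylidenedioxy-10α-triethylsilyloxy-1αH,5αH,7αH-guaiane-4α,6α,11-triol, via 4α-hydroperoxide 16 (not isolated)
Conditions: Mn(dpm)3 (tris(dipivaloylmethanato)manganese, 10 mol %), PhSiH3 (2.5 equiv), O2 (1 atm), i-PrOH/CH2Cl2, 0 °C; then PPh3
Reagents that add atoms: dioxygen, O=O
Why: In this Mukaiyama hydration hydrogen-atom transfer to C15 gives the tertiary C4 radical, which should capture O2 on the convex α face (the side of H5, away from C6 and the seven-membered ring), so C4 is set with OH α and methyl β.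

Step 9
Reactants: 17 12,13-isopropylidenedioxy-10α-triethylsilyloxy-1αH,5αH,7αH-guaiane-4α,6α,11-triol
Product: 18 1αH,5αH,7αH-guaiane-4α,6α,10α,11,12,13-hexaol
Conditions: 1 M aq HCl/THF (1:4), rt
Reagents that add atoms: none
Why: Dilute acid should hydrolyse the isopropylidene ketal and the tertiary triethylsilyl ether in one operation, the non-allylic tertiary alcohols should tolerate it at rt, and no C–O bond at a stereocentre is broken.

Step 10
Reactants: 18 1αH,5αH,7αH-guaiane-4α,6α,10α,11,12,13-hexaol
Product: 19 CNP0179913.1 (4α,6α,10α,11-tetrahydroxy-1αH,5αH,7αH-guaiane-12,13-diyl diacetate)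
Conditions: Ac2O (2.1 equiv), pyridine, −20 to 0 °C
Reagents that add atoms: acetic anhydride, CC(=O)OC(C)=O
Why: This is a rate-selective acylation in which the two primary hydroxyls should react well before the secondary C6–OH (flanked by two branched carbons) and the three tertiary hydroxyls, and C11 is not stereogenic, so no new stereocentre arises.

Compound list
1 | 3-methylcyclohept-2-en-1-one | CC1=CC(=O)CCCC1 | starting material
2 | (1R,7R)-7-methyl-8-oxabicyclo[5.1.0]octan-2-one (α-epoxide across C1–C10, ketone at C5) | C1CC[C@@]2(C)O[C@H]2C(=O)C1 | intermediate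
3 | hydrazone of 2 | C1CC[C@@]2(C)O[C@H]2C(=NN)C1 | intermediate
4 | (R)-1-methylcyclohept-2-en-1-ol | C1CC[C@@](C)(O)C=CC1 | intermediate
5 | (R)-triethyl[(1-methylcyclohept-2-en-1-yl)oxy]silane | C1CC[C@@](C)(O[Si](CC)(CC)CC)C=CC1 | intermediate
6 | (R)-4-methyl-4-(triethylsilyloxy)cyclohept-2-en-1-one | C1CC[C@@](C)(O[Si](CC)(CC)CC)C=CC1=O | intermediate
7 | 2,2-dimethyl-1,3-dioxan-5-one | CC1(C)OCC(=O)CO1 | starting material
8 | lithium cross-conjugated dienolate of 6 (C6–OLi, C6=C7, C1=C5) | [Li]OC1=CCC[C@@](C)(O[Si](CC)(CC)CC)C=C1 | intermediate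
9 | (4R,7S)-7-(5-hydroxy-2,2-dimethyl-1,3-dioxan-5-yl)-4-methyl-4-(triethylsilyloxy)cyclohept-2-en-1-one (side chain β, OSiEt3 α) | CC1(C)OCC(O)(CO1)[C@@H]2CC[C@@](C)(O[Si](CC)(CC)CC)C=CC2=O | intermediate
10 | 4-iodobut-1-yne | C#CCCI | starting material
11 | but-3-yn-1-yl radical | [CH2]CC#C | intermediate
12 | C5 radical after addition of 11 to C1 (but-3-ynyl chain β) | CC1(C)OCC(O)(CO1)[C@@H]2CC[C@@](C)(O[Si](CC)(CC)CC)[C@H](CCC#C)[CH]C2=O | intermediate
13 | C15 vinyl radical after 5-exo-dig closure | CC1(C)OCC(O)(CO1)[C@@H]2CC[C@@](C)(O[Si](CC)(CC)CC)[C@@H]3CCC(=[CH])[C@@H]3C2=O | intermediate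
14 | 11-hydroxy-12,13-isopropylidenedioxy-10α-triethylsilyloxy-1αH,5αH,7αH-guai-4(15)-en-6-one | CC1(C)OCC(O)(CO1)[C@@H]2CC[C@@](C)(O[Si](CC)(CC)CC)[C@@H]3CCC(=C)[C@@H]3C2=O | intermediate
15 | 12,13-isopropylidenedioxy-10α-triethylsilyloxy-1αH,5αH,7αH-guai-4(15)-ene-6α,11-diol | CC1(C)OCC(O)(CO1)[C@@H]2CC[C@@](C)(O[Si](CC)(CC)CC)[C@@H]3CCC(=C)[C@@H]3[C@H]2O | intermediate
16 | 4α-hydroperoxide of 17 | CC1(C)OCC(O)(CO1)[C@@H]2CC[C@@](C)(O[Si](CC)(CC)CC)[C@@H]3CC[C@@](C)(OO)[C@@H]3[C@H]2O | intermediate
17 | 12,13-isopropylidenedioxy-10α-triethylsilyloxy-1αH,5αH,7αH-guaiane-4α,6α,11-triol | CC1(C)OCC(O)(CO1)[C@@H]2CC[C@@](C)(O[Si](CC)(CC)CC)[C@@H]3CC[C@@](C)(O)[C@@H]3[C@H]2O | intermediate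
18 | 1αH,5αH,7αH-guaiane-4α,6α,10α,11,12,13-hexaol | OCC(O)(CO)[C@@H]1CC[C@@](C)(O)[C@@H]2CC[C@@](C)(O)[C@@H]2[C@H]1O | intermediate
19 | CNP0179913.1, (1R,4R,5S,6S,7R,10R)-4,6,10,11-tetrahydroxyguaiane-12,13-diyl diacetate | CC(=O)OCC(O)(COC(C)=O)[C@@H]1CC[C@@](C)(O)[C@@H]2CC[C@@](C)(O)[C@@H]2[C@H]1O | target

Total step count: 10. Longest linear sequence: 10 (from 1; 7 and 10 are bought).

Steps most likely to fail

Step 6.
- What may go wrong: hydrogen abstraction by the C5 radical before ring closure; slow addition of a primary radical next to the quaternary C10; loss of facial selectivity at C1 if the bulky C7 side chain pushes the ring into a conformer with C14, not OSiEt3, pseudo-axial.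
- Fallback: a stepwise polar annulation that sets out from 9 and comes back at 14. Compound 9 would be treated with but-3-enylmagnesium bromide and CuBr·SMe2 in THF at −78 °C in the presence of excess Me3SiCl, with Et3N added before work-up. By 1,4-addition and O-silylation this should give the C5=C6 trimethylsilyl enol ether of the 1β-(but-3-enyl) ketone with C11–OSiMe3 F1. Pd(OAc)2 in DMSO under O2 should then form C4–C5 by 5-exo-trig attack of the enolate of divalent palladium on the alkene, followed by β-hydride elimination to the exocyclic methylene. A citric acid wash should free the C11 hydroxyl and give 14.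

Step 5.
- What may go wrong: proton transfer between the dienolate and the enolizable ketone 7; retro-aldol cleavage on work-up; poor facial selectivity at C7.
- Fallback: the order of steps 5 and 6 is exchanged and C7 is set by protonation instead of C–C bond formation, setting out from 6 and coming back at 14. Compound 6 would be annulated with 10 under the conditions of step 6, free of any influence of a C7 substituent, to the side-chain-free bicyclic ketone F2. LDA followed by N-chlorosuccinimide would give the 7-chloro ketone F3. A Darzens condensation with 7 (t-BuOK, THF, −78 to 0 °C) would give the C7–C11 spiro epoxy ketone F4, whose configuration does not matter. SmI2 in THF/MeOH at −78 °C would open the epoxide to the samarium enolate, and its protonation on the convex α face should give 14 with H7 α.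

Step 8.
- What may go wrong: oxygen capture on both faces of the planar C4 radical, or simple reduction of the radical.

Further compounds
F1 | step 6 | C5=C6 trimethylsilyl enol ether of the 1β-(but-3-enyl) ketone with C11–OSiMe3 | CC1(C)OCC(O[Si](C)(C)C)(CO1)[C@@H]2CC[C@@](C)(O[Si](CC)(CC)CC)[C@H](CCC=C)C=C2O[Si](C)(C)C
F2 | step 5 | 10α-triethylsilyloxy-11,12,13-trinor-1αH,5αH-guai-4(15)-en-6-one | C1CC[C@@](C)(O[Si](CC)(CC)CC)[C@@H]2CCC(=C)[C@@H]2C1=O
F3 | step 5 | 7-chloro derivative of F2 (C7 epimers) | ClC1CC[C@@](C)(O[Si](CC)(CC)CC)[C@@H]2CCC(=C)[C@@H]2C1=O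
F4 | step 5 | C7–C11 spiro epoxy ketone with the 12,13-isopropylidene ketal (C7 epimers) | CC1(C)OCC2(CO1)OC23CC[C@@](C)(O[Si](CC)(CC)CC)[C@@H]4CCC(=C)[C@@H]4C3=O
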